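**Retrosynthetic overview**
1. The dihydrofuran is the only ring made and is closed last: C2–O1 by 5-exo opening of a threo 2,3-epoxy alcohol by the 4'-phenoxide (inversion at C2).
2. The epoxide comes from hydroxyl-directed, A(1,3)-controlled epoxidation of an (R)-aryl(2-methylprop-1-enyl)carbinol.
3. Aryl–C(=O) bond: an ortho-lithiated West carbinol (C11, from resorcinol) is joined late to an East cinnamoyl Weinreb amide (C9, from 4-iodophenol and methyl acrylate), which gives the chalcone.
4. West carbinol: resorcinol bis-SEM ether, directed ortho-metalation/formylation, then catalytic asymmetric alkenylzinc addition (sets C3).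
5. Both benzene rings are bought.

Assumption: the SMILES is read as (2S,3S), i.e. the 3-OH trans to the 2-(2-hydroxypropan-2-yl) group.

**Route**

Step 1
Reactants: 1 resorcinol
Product: 2 1,3-bis{[2-(trimethylsilyl)ethoxy]methoxy}benzene
Conditions: NaH (2.4 equiv), SEMCl (2.3 equiv), THF–DMF, 0 °C → rt
Reagents that add atoms: SEMCl, 2-(trimethylsilyl)ethoxymethyl chloride, C[Si](C)(C)CCOCCl
Why: Williamson-type O-alkylation of the bis-phenoxide; the SEM acetal is base-stable, fluoride-labile and an ortho-directing group for both later lithiations.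

Step 2
Reactants: 2 1,3-bis{[2-(trimethylsilyl)ethoxy]methoxy}benzene
Product: 4 2,6-bis{[2-(trimethylsilyl)ethoxy]methoxy}benzaldehyde, via aryllithium 3 (not isolated)
Conditions: n-BuLi (1.1 equiv), TMEDA, THF, 0 °C, 1 h; DMF, −78 → 0 °C; H2O
Reagents that add atoms: DMF, N,N-dimethylformamide, CN(C)C=O
Why: Directed ortho-metalation at the position flanked by both OSEM groups, followed by Bouveault formylation.

Step 3
Reactants: 4 2,6-bis{[2-(trimethylsilyl)ethoxy]methoxy}benzaldehyde; 5 1-bromo-2-methylprop-1-ene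
Product: 8 (1R)-1-(2,6-bis{[2-(trimethylsilyl)ethoxy]methoxy}phenyl)-3-methylbut-2-en-1-ol, via alkenyllithium 6 (not isolated), via dialkenylzinc 7 (not isolated)
Conditions: 5, t-BuLi (2 equiv), Et2O, −78 °C; ZnBr2 (0.5 equiv), → 0 °C; TEEDA, (+)-MIB (5 mol %), toluene–hexane, 0 °C; then 4; work-up at pH ≥ 7, Et3N-deactivated silica
Reagents that add atoms: none
Why: Amino-alcohol-catalysed enantioselective alkenylzinc addition to an aldehyde (Noyori-type, Walsh vinylation protocol); (+)-MIB, the enantiomer of the ligand that gives (S)-carbinols from aryl aldehydes, delivers the alkenyl group to the Re face and sets the carbinol as R (later C3, S).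

Step 4
Reactants: 9 4-iodophenol; 10 methyl acrylate
Product: 11 methyl (2E)-3-(4-hydroxyphenyl)prop-2-enoate
Conditions: Pd(OAc)2 (2 mol %), n-Bu4NCl, NaHCO3, DMF, 80 °C
Reagents that add atoms: none
Why: Mizoroki–Heck reaction (Jeffery conditions); syn insertion and syn β-hydride elimination give the E-alkene.

Step 5
Reactants: 11 methyl (2E)-3-(4-hydroxyphenyl)prop-2-enoate
Product: 12 methyl (2E)-3-{4-[(tert-butyldimethylsilyl)oxy]phenyl}prop-2-enoate
Conditions: TBSCl, imidazole, DMF, rt
Reagents that add atoms: TBSCl, tert-butyldimethylsilyl chloride, CC(C)(C)[Si](C)(C)Cl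
Why: Silylation masks the acidic phenol before the organometallic steps.

Step 6
Reactants: 12 methyl (2E)-3-{4-[(tert-butyldimethylsilyl)oxy]phenyl}prop-2-enoate
Product: 13 (2E)-3-{4-[(tert-butyldimethylsilyl)oxy]phenyl}-N-methoxy-N-methylprop-2-enamide
Conditions: MeNH(OMe)·HCl (1.5 equiv), i-PrMgCl (3 equiv), THF, −20 → 0 °C
Reagents that add atoms: N,O-dimethylhydroxylamine hydrochloride, CNOC.Cl
Why: Aminolysis of the ester by the chloromagnesium amide formed in the flask (Weinreb amide synthesis); the E-alkene and aryl silyl ether are untouched.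

Step 7
Reactants: 8 (1R)-1-(2,6-bis{[2-(trimethylsilyl)ethoxy]methoxy}phenyl)-3-methylbut-2-en-1-ol; 13 (2E)-3-{4-[(tert-butyldimethylsilyl)oxy]phenyl}-N-methoxy-N-methylprop-2-enamide
Product: 15 (2E)-1-{3-[(1R)-1-hydroxy-3-methylbut-2-en-1-yl]-2,4-bis{[2-(trimethylsilyl)ethoxy]methoxy}phenyl}-3-{4-[(tert-butyldimethylsilyl)oxy]phenyl}prop-2-en-1-one, via dilithio species 14 (not isolated)
Conditions: n-BuLi (1.05 equiv), THF, −78 °C; s-BuLi (1.3 equiv), TMEDA, −78 °C, 1 h; 13, −78 → −20 °C; H2O then pH 7 buffer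
Reagents that add atoms: none
Why: OSEM-directed ortho-metalation of the lithium alkoxide (the two positions ortho to OSEM are equivalent) and Weinreb ketone synthesis; 1,2-addition stops at the ketone and joins the two halves as the E-chalcone without touching the stereocentre.

Step 8
Reactants: 15 (the protected chalcone carbinol)
Product: 16 (2E)-1-{2,4-dihydroxy-3-[(1R)-1-hydroxy-3-methylbut-2-en-1-yl]phenyl}-3-(4-hydroxyphenyl)prop-2-en-1-one
Conditions: TBAF (8 equiv), THF–DMPU, 0 → 45 °C; pH 7 phosphate buffer; used crude at once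
Reagents that add atoms: none
Why: Fluoride-induced fragmentation of the two aryl SEM ethers and cleavage of the aryl TBS ether under non-acidic conditions, which the acid-labile benzylic allylic alcohol tolerates.

Step 9
Reactants: 16 (the unprotected chalcone carbinol)
Product: 18 brosimacutin G, via epoxy alcohol 17 (not isolated)
Conditions: mCPBA (1.05 equiv), NaHCO3, CH2Cl2–EtOAc, −20 → 0 °C; then MeOH, K2CO3 (3 equiv), 0 °C → rt; NaH2PO4 work-up
Reagents that add atoms: mCPBA, meta-chloroperoxybenzoic acid, OOC(=O)c1cccc(Cl)c1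
Why: Hydroxyl-directed (Henbest) peracid epoxidation of the Z-substituted allylic alcohol under A(1,3) control gives the threo epoxy alcohol (new centre R); the 4'-phenoxide (the chelated 2'-OH stays protonated under carbonate) then opens it by 5-exo-tet SN2 at the secondary carbon with inversion, giving C2 = S trans to the 3-OH.

**Compound list**
1 | resorcinol | Oc1cccc(O)c1 | starting material
2 | 1,3-bis{[2-(trimethylsilyl)ethoxy]methoxy}benzene | C[Si](C)(C)CCOCOc1cccc(OCOCC[Si](C)(C)C)c1 | intermediate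
3 | (2,6-bis{[2-(trimethylsilyl)ethoxy]methoxy}phenyl)lithium | [Li]c1c(OCOCC[Si](C)(C)C)cccc1OCOCC[Si](C)(C)C | intermediate
4 | 2,6-bis{[2-(trimethylsilyl)ethoxy]methoxy}benzaldehyde | O=Cc1c(OCOCC[Si](C)(C)C)cccc1OCOCC[Si](C)(C)C | intermediate
5 | 1-bromo-2-methylprop-1-ene | CC(C)=CBr | starting material
6 | (2-methylprop-1-en-1-yl)lithium | CC(C)=C[Li] | intermediate
7 | bis(2-methylprop-1-en-1-yl)zinc | CC(C)=C[Zn]C=C(C)C | intermediate
8 | (1R)-1-(2,6-bis{[2-(trimethylsilyl)ethoxy]methoxy}phenyl)-3-methylbut-2-en-1-ol | CC(C)=C[C@@H](O)c1c(OCOCC[Si](C)(C)C)cccc1OCOCC[Si](C)(C)C | intermediate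
9 | 4-iodophenol | Oc1ccc(I)cc1 | starting material
10 | methyl acrylate | C=CC(=O)OC | starting material
11 | methyl (2E)-3-(4-hydroxyphenyl)prop-2-enoate | COC(=O)/C=C/c1ccc(O)cc1 | intermediate
12 | methyl (2E)-3-{4-[(tert-butyldimethylsilyl)oxy]phenyl}prop-2-enoate | COC(=O)/C=C/c1ccc(O[Si](C)(C)C(C)(C)C)cc1 | intermediate
13 | (2E)-3-{4-[(tert-butyldimethylsilyl)oxy]phenyl}-N-methoxy-N-methylprop-2-enamide | CON(C)C(=O)/C=C/c1ccc(O[Si](C)(C)C(C)(C)C)cc1 | intermediate
14 | lithium (1R)-1-(3-lithio-2,6-bis{[2-(trimethylsilyl)ethoxy]methoxy}phenyl)-3-methylbut-2-en-1-olate | CC(C)=C[C@@H](O[Li])c1c(OCOCC[Si](C)(C)C)ccc([Li])c1OCOCC[Si](C)(C)C | intermediate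
15 | (2E)-1-{3-[(1R)-1-hydroxy-3-methylbut-2-en-1-yl]-2,4-bis{[2-(trimethylsilyl)ethoxy]methoxy}phenyl}-3-{4-[(tert-butyldimethylsilyl)oxy]phenyl}prop-2-en-1-one | CC(C)=C[C@@H](O)c1c(OCOCC[Si](C)(C)C)ccc(C(=O)/C=C/c2ccc(O[Si](C)(C)C(C)(C)C)cc2)c1OCOCC[Si](C)(C)C | intermediate
16 | (2E)-1-{2,4-dihydroxy-3-[(1R)-1-hydroxy-3-methylbut-2-en-1-yl]phenyl}-3-(4-hydroxyphenyl)prop-2-en-1-one | CC(C)=C[C@@H](O)c1c(O)ccc(C(=O)/C=C/c2ccc(O)cc2)c1O | intermediate
17 | (2E)-1-{3-[(S)-[(2R)-3,3-dimethyloxiran-2-yl](hydroxy)methyl]-2,4-dihydroxyphenyl}-3-(4-hydroxyphenyl)prop-2-en-1-one | O[C@H]([C@H]1OC1(C)C)c1c(O)ccc(C(=O)/C=C/c2ccc(O)cc2)c1O | intermediate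
18 | brosimacutin G, (2E)-1-[(2S,3S)-3,4-dihydroxy-2-(2-hydroxypropan-2-yl)-2,3-dihydro-1-benzofuran-5-yl]-3-(4-hydroxyphenyl)prop-2-en-1-one | CC(C)(O)[C@H]1Oc2ccc(C(=O)/C=C/c3ccc(O)cc3)c(O)c2[C@@H]1O | target

**Totals**
Total step count: 9.
Longest linear sequence: 6 steps (1, 2, 3, 7, 8, 9; equally 4, 5, 6, 7, 8, 9).

**Steps most likely to fail, with fallbacks**

The asymmetric alkenylation (step 3) is the first risk. Aldehyde 4 is hindered and carries two chelating acetal oxygens, so conversion or ee in the ligand-accelerated zinc addition may be poor. The fallback sets out from 4 and comes back at 8. Alkenyllithium 6 is added without ligand (THF, −78 °C) to give the racemic allylic alcohol F1. This is oxidised with MnO2 (CH2Cl2, rt) to the aryl alkenyl ketone F2. F2 is reduced with Me-CBS (whichever enantiomer delivers the R carbinol) and catecholborane (toluene, −78 °C), the twisted 2,6-disubstituted aryl group expected to act as the large substituent, to give 8. The sense of this reduction is not certain for such a ketone; it would be checked by Mosher ester analysis.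

The fragment coupling (step 7) is the second risk. The alkoxide–aryllithium 14 may form sluggishly, aggregate, or add poorly to 13. The fallback sets out from 4 and comes back at 15, moving the acylation ahead of the stereocentre. The aldehyde is masked in the flask with lithium N-methylpiperazide (Comins protection) as the lithium amino alkoxide F3. This is lithiated next to OSEM with s-BuLi/TMEDA to the aryllithium F4, which is acylated with 13 and hydrolysed on work-up to the keto aldehyde F5. The (+)-MIB-catalysed addition of 7 under the conditions of step 3 then gives 15; organozinc reagents add to the aldehyde and leave the enone alone.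

The end game (step 9, and the fragile polyphenol 16 that feeds it) is the third risk. The free phenols may erode the directed epoxidation, or 16 may cyclodehydrate to a chromene. The fallback sets out from 15 and comes back at 18. The fully protected carbinol is epoxidised with mCPBA/NaHCO3 (same A(1,3)-controlled threo delivery, no free phenols) to the protected epoxy alcohol F6. TBAF (THF, 0 → 45 °C) then unmasks the phenoxides, and the 4'-phenoxide closes the ring to give 18 directly. The weakness of this fallback is regiochemistry: if the 2'-OSEM is cleaved first, the 7-acyl regioisomer forms and has to be separated by chromatography.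

**Further compounds**
F1 | step 3 | rac-1-(2,6-bis{[2-(trimethylsilyl)ethoxy]methoxy}phenyl)-3-methylbut-2-en-1-ol | CC(C)=CC(O)c1c(OCOCC[Si](C)(C)C)cccc1OCOCC[Si](C)(C)C
F2 | step 3 | 1-(2,6-bis{[2-(trimethylsilyl)ethoxy]methoxy}phenyl)-3-methylbut-2-en-1-one | CC(C)=CC(=O)c1c(OCOCC[Si](C)(C)C)cccc1OCOCC[Si](C)(C)C
F3 | step 7 | lithium (2,6-bis{[2-(trimethylsilyl)ethoxy]methoxy}phenyl)(4-methylpiperazin-1-yl)methanolate | [Li]OC(N1CCN(C)CC1)c1c(OCOCC[Si](C)(C)C)cccc1OCOCC[Si](C)(C)C
F4 | step 7 | lithium (3-lithio-2,6-bis{[2-(trimethylsilyl)ethoxy]methoxy}phenyl)(4-methylpiperazin-1-yl)methanolate | [Li]OC(N1CCN(C)CC1)c1c(OCOCC[Si](C)(C)C)ccc([Li])c1OCOCC[Si](C)(C)C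
F5 | step 7 | 3-[(2E)-3-{4-[(tert-butyldimethylsilyl)oxy]phenyl}prop-2-enoyl]-2,6-bis{[2-(trimethylsilyl)ethoxy]methoxy}benzaldehyde | O=Cc1c(OCOCC[Si](C)(C)C)ccc(C(=O)/C=C/c2ccc(O[Si](C)(C)C(C)(C)C)cc2)c1OCOCC[Si](C)(C)C
F6 | step 9 | (2E)-1-{3-[(S)-[(2R)-3,3-dimethyloxiran-2-yl](hydroxy)methyl]-2,4-bis{[2-(trimethylsilyl)ethoxy]methoxy}phenyl}-3-{4-[(tert-butyldimethylsilyl)oxy]phenyl}prop-2-en-1-one | O[C@H]([C@H]1OC1(C)C)c1c(OCOCC[Si](C)(C)C)ccc(C(=O)/C=C/c2ccc(O[Si](C)(C)C(C)(C)C)cc2)c1OCOCC[Si](C)(C)C
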